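**Strategy.** The target is cut at the C6–O–C4' diaryl ether into a ring A aryl triflate and a ring B phenol. Everything rests on taking ring A apart into two open three-carbon chains. Its C5–C6(O)–C1(CO2H) segment is an acetoacetate, and its C2(heptyl)–C3–C4(OMe) segment is a masked 1,3-dielectrophile. A TiCl4-mediated formal [3+3] cyclocondensation exploits this pattern. It forms C4–C5 and C1–C2 and aromatises in one operation, with the C6 phenol and the C4 methyl ether already differentiated. The precursors are the bis(trimethylsilyl) dienol ether of benzyl acetoacetate and octanoyl ketene dimethyl acetal. Ring B, C5' methoxy included, comes from a dioxinone polyketide chain.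

Key step: step 4

Remark on numbering: ring A has C1 (carboxyl), C2 (heptyl), C4 (OMe) and C6 (ether O). Ring B has C1' (carboxyl), C2' (OH), C4' (ether O), C5' (OMe) and C6' (heptyl).

Assumption: the target has no stereocentre. The alkene geometries of 5, 6 and 7 and the enolisable centre of 14 are erased on aromatisation, so they are left open (6 is drawn in one geometry; either serves).

**Step 1**
Reactants: 1 octanoyl chloride; 2 1,1-dimethoxyethene
Product: 3 1,1-dimethoxydec-1-en-3-one
Conditions: 2 (1.5 equiv), pyridine (1.2 equiv), CH2Cl2, 0 °C to rt, anhydrous; filtration and bulb-to-bulb distillation, no aqueous acid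
Reagents that add atoms: none
Why: This is a C-acylation of a ketene acetal, in which the electron-rich methylene carbon of 2 attacks the acylpyridinium ion and pyridine removes the acidified proton from the dialkoxycarbenium ion before chloride can demethylate it, while being too weak a base to convert 1 into a ketene.

**Step 2**
Reactants: 4 benzyl acetoacetate
Product: 5 benzyl 3-(trimethylsilyloxy)but-2-enoate (E/Z mixture)
Conditions: Me3SiCl, Et3N, toluene, rt
Reagents that add atoms: chlorotrimethylsilane, C[Si](C)(C)Cl
Why: Silyl enol ether formation by soft enolisation should silylate the ketone oxygen of the β-keto ester, because the hydrogen-bonded enol is the only acidic site.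

**Step 3**
Reactants: 5 benzyl 3-(trimethylsilyloxy)but-2-enoate
Product: 6 1-benzyloxy-1,3-bis(trimethylsilyloxy)buta-1,3-diene
Conditions: LiN(iPr)2, THF, −78 °C; Me3SiCl, −78 to 0 °C; used without chromatography
Reagents that add atoms: chlorotrimethylsilane, C[Si](C)(C)Cl
Why: Kinetic γ-deprotonation of the vinylogous ester methyl group followed by O-silylation of the dienolate (silyl ketene acetal formation) should give the bis(silyloxy)diene, since the hindered amide base does not attack the benzyl ester at −78 °C.

**Step 4**
Reactants: 6 1-benzyloxy-1,3-bis(trimethylsilyloxy)buta-1,3-diene; 3 1,1-dimethoxydec-1-en-3-one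
Product: 8 benzyl 2-heptyl-6-hydroxy-4-methoxybenzoate, via open-chain silyl enol ether 7 (not isolated)
Conditions: TiCl4 (1.1 equiv), CH2Cl2, −78 to 20 °C; then 10% aq. HCl
Reagents that add atoms: none
Why: TiCl4 binds the ketone oxygen of 3 and gives the push–pull enone dialkoxycarbenium character, so the unsubstituted terminus of 6 adds at the acetal carbon in a vinylogous Mukaiyama–Michael sense (C5–C4 bond) and one methoxy group leaves to give 7. After Lewis acid-mediated E/Z equilibration of the new vinylogous ester, the silyl enol ether carbon of 7 (future C1) attacks the heptyl ketone (C1–C2 bond), and loss of water aromatises the ring. The closest known reaction type is the TiCl4-mediated formal [3+3] cyclocondensation of 1,3-bis(silyloxy)-1,3-dienes with 3-alkoxy and 1,1-dialkoxy enones to salicylates. Ring A closes by a 6-(enolendo)-exo-trig Mukaiyama aldol, a favoured mode, and no stereocentre is formed. The step needs site selectivity between the two electrophilic carbons of 3, because the reverse orientation would place heptyl at C4 and methoxy at C6. This selectivity is secured because the complexed ketone is deactivated as part of a vinylogous carbonate, while the acetal carbon carries the positive charge and meets the less hindered, more nucleophilic diene terminus first.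

**Step 5**
Reactants: 8 benzyl 2-heptyl-6-hydroxy-4-methoxybenzoate
Product: 9 benzyl 2-heptyl-4-methoxy-6-(trifluoromethylsulfonyloxy)benzoate
Conditions: Tf2O, pyridine, CH2Cl2, 0 °C
Reagents that add atoms: trifluoromethanesulfonic anhydride, O=S(=O)(OS(=O)(=O)C(F)(F)F)C(F)(F)F
Why: O-sulfonylation (aryl triflate formation) should be clean because the C6 phenol is the only nucleophilic site and pyridine breaks its hydrogen bond to the ester.

**Step 6**
Reactants: 1 octanoyl chloride
Product: 10 N-methoxy-N-methyloctanamide
Conditions: MeNHOMe·HCl, Et3N (2.2 equiv), CH2Cl2, 0 °C to rt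
Reagents that add atoms: N,O-dimethylhydroxylamine hydrochloride, CNOC.Cl
Why: Acylation of the amine by an acid chloride (Weinreb amide formation) is a routine amide synthesis.

**Step 7**
Reactants: 11 2,2,6-trimethyl-4H-1,3-dioxin-4-one; 12 methoxyacetyl chloride
Product: 13 6-(3-methoxy-2-oxopropyl)-2,2-dimethyl-4H-1,3-dioxin-4-one
Conditions: 11 (2 equiv), LiN(SiMe3)2 (2 equiv), THF, −78 °C; 12 (1 equiv), −78 °C; aq. NH4Cl
Reagents that add atoms: none
Why: In this vinylogous Claisen-type γ-C-acylation of the lithium dienolate of the dioxinone, the second equivalent of dienolate takes up the acidic proton of 13 and so prevents double acylation.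

**Step 8**
Reactants: 13 6-(3-methoxy-2-oxopropyl)-2,2-dimethyl-4H-1,3-dioxin-4-one; 10 N-methoxy-N-methyloctanamide
Product: 14 6-(3-methoxy-2,4-dioxoundecyl)-2,2-dimethyl-4H-1,3-dioxin-4-one (racemic, enolisable)
Conditions: LiN(iPr)2 (2.2 equiv), THF, −78 to −40 °C; 10, −78 to −20 °C; cold 1 M HCl
Reagents that add atoms: none
Why: In this Claisen condensation of a keto-dioxinone dianion, the last-formed and most basic carbanion (the methoxy-bearing carbon) is acylated, and the chelated tetrahedral adduct of the Weinreb amide survives until the quench, so no over-addition occurs.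

**Step 9**
Reactants: 14 6-(3-methoxy-2,4-dioxoundecyl)-2,2-dimethyl-4H-1,3-dioxin-4-one
Product: 15 5-heptyl-7-hydroxy-6-methoxy-2,2-dimethyl-4H-1,3-benzodioxin-4-one
Conditions: Et3N, CH2Cl2, rt
Reagents that add atoms: none
Why: In this biomimetic intramolecular aldol condensation and aromatisation of a diketo-dioxinone, the dioxinone C5 attacks the heptyl ketone to form the six-membered ring, water is lost and the remaining ketone tautomerises to the C4' phenol, while the acetonide stays in place and masks the C1' carboxyl and the C2' hydroxyl together.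

**Step 10**
Reactants: 9 benzyl 2-heptyl-4-methoxy-6-(trifluoromethylsulfonyloxy)benzoate; 15 5-heptyl-7-hydroxy-6-methoxy-2,2-dimethyl-4H-1,3-benzodioxin-4-one
Product: 16 benzyl 2-heptyl-6-[(5-heptyl-6-methoxy-2,2-dimethyl-4-oxo-4H-1,3-benzodioxin-7-yl)oxy]-4-methoxybenzoate
Conditions: Pd(OAc)2 (5 mol %), 2-di-tert-butylphosphino-2',4',6'-triisopropylbiphenyl (10 mol %), K3PO4 (2 equiv), toluene, 100 °C, 9 added slowly
Reagents that add atoms: none
Why: In this Buchwald–Hartwig-type C–O coupling, zerovalent palladium inserts into the C6–OTf bond, the only free phenol (C4'–OH of 15) exchanges onto the metal, and the bulky biaryl phosphine together with the ortho ester of ring A accelerates the reductive elimination.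

**Step 11**
Reactants: 16 benzyl 2-heptyl-6-[(5-heptyl-6-methoxy-2,2-dimethyl-4-oxo-4H-1,3-benzodioxin-7-yl)oxy]-4-methoxybenzoate
Product: 17 benzyl 4-{2-[(benzyloxy)carbonyl]-3-heptyl-5-methoxyphenoxy}-6-heptyl-2-hydroxy-5-methoxybenzoate
Conditions: BnOH (5 equiv), NaH (3 equiv), THF, 0 °C to rt; then 1 M HCl
Reagents that add atoms: benzyl alcohol, OCc1ccccc1
Why: Alkoxide transesterification of the benzodioxinone (addition–elimination at the lactone-type carbonyl with loss of acetone) should free the C2' phenol, and any exchange at the ring A ester is degenerate because that ester is also benzyl.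

**Step 12**
Reactants: 17 benzyl 4-{2-[(benzyloxy)carbonyl]-3-heptyl-5-methoxyphenoxy}-6-heptyl-2-hydroxy-5-methoxybenzoate
Product: 18 4-(2-carboxy-3-heptyl-5-methoxyphenoxy)-6-heptyl-2-hydroxy-5-methoxybenzoic acid (target)
Conditions: H2 (1 atm), 10% Pd/C, EtOAc, rt
Reagents that add atoms: none
Why: Catalytic hydrogenolysis should cleave both benzyl esters at the unhindered benzylic C–O bonds under neutral conditions, leaving the aryl ethers untouched and avoiding the acid or heat that could decarboxylate the salicylic acid of ring B.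

**Compound list**
1 | octanoyl chloride | CCCCCCCC(=O)Cl | starting material
2 | 1,1-dimethoxyethene | C=C(OC)OC | starting material
3 | 1,1-dimethoxydec-1-en-3-one | CCCCCCCC(=O)C=C(OC)OC | intermediate
4 | benzyl acetoacetate | CC(=O)CC(=O)OCc1ccccc1 | starting material
5 | benzyl 3-(trimethylsilyloxy)but-2-enoate (E/Z mixture) | CC(O[Si](C)(C)C)=CC(=O)OCc1ccccc1 | intermediate
6 | 1-benzyloxy-1,3-bis(trimethylsilyloxy)buta-1,3-diene (drawn 1E; either geometry serves) | C=C(O[Si](C)(C)C)/C=C(/O[Si](C)(C)C)OCc1ccccc1 | intermediate
7 | benzyl 5-methoxy-7-oxo-3-(trimethylsilyloxy)tetradeca-2,5-dienoate (geometries equilibrate) | CCCCCCCC(=O)C=C(OC)CC(O[Si](C)(C)C)=CC(=O)OCc1ccccc1 | intermediate (not isolated)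
8 | benzyl 2-heptyl-6-hydroxy-4-methoxybenzoate | CCCCCCCc1cc(OC)cc(O)c1C(=O)OCc1ccccc1 | intermediate
9 | benzyl 2-heptyl-4-methoxy-6-(trifluoromethylsulfonyloxy)benzoate | CCCCCCCc1cc(OC)cc(OS(=O)(=O)C(F)(F)F)c1C(=O)OCc1ccccc1 | intermediate
10 | N-methoxy-N-methyloctanamide | CCCCCCCC(=O)N(C)OC | intermediate
11 | 2,2,6-trimethyl-4H-1,3-dioxin-4-one | CC1=CC(=O)OC(C)(C)O1 | starting material
12 | methoxyacetyl chloride | COCC(=O)Cl | starting material
13 | 6-(3-methoxy-2-oxopropyl)-2,2-dimethyl-4H-1,3-dioxin-4-one | COCC(=O)CC1=CC(=O)OC(C)(C)O1 | intermediate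
14 | 6-(3-methoxy-2,4-dioxoundecyl)-2,2-dimethyl-4H-1,3-dioxin-4-one (racemic, enolisable) | CCCCCCCC(=O)C(OC)C(=O)CC1=CC(=O)OC(C)(C)O1 | intermediate
15 | 5-heptyl-7-hydroxy-6-methoxy-2,2-dimethyl-4H-1,3-benzodioxin-4-one | CCCCCCCc1c(OC)c(O)cc2OC(C)(C)OC(=O)c12 | intermediate
16 | benzyl 2-heptyl-6-[(5-heptyl-6-methoxy-2,2-dimethyl-4-oxo-4H-1,3-benzodioxin-7-yl)oxy]-4-methoxybenzoate | CCCCCCCc1cc(OC)cc(Oc2cc3OC(C)(C)OC(=O)c3c(CCCCCCC)c2OC)c1C(=O)OCc1ccccc1 | intermediate
17 | benzyl 4-{2-[(benzyloxy)carbonyl]-3-heptyl-5-methoxyphenoxy}-6-heptyl-2-hydroxy-5-methoxybenzoate | CCCCCCCc1cc(OC)cc(Oc2cc(O)c(C(=O)OCc3ccccc3)c(CCCCCCC)c2OC)c1C(=O)OCc1ccccc1 | intermediate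
18 | 4-(2-carboxy-3-heptyl-5-methoxyphenoxy)-6-heptyl-2-hydroxy-5-methoxybenzoic acid | CCCCCCCc1cc(OC)cc(Oc2cc(O)c(C(=O)O)c(CCCCCCC)c2OC)c1C(=O)O | target

**Total step count:** 12
**Longest linear sequence:** 7 steps (steps 2, 3, 4, 5, 10, 11 and 12, from 4 to 18)

**Steps most likely to fail**

**Step 4.**
- What may go wrong: the first C–C bond may form with poor site selectivity between the acetal carbon and the ketone. The moisture-sensitive ketene acetal may also be hydrolysed or demethylated by the Lewis acid before it is attacked.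
- Fallback: a biomimetic polyketide aromatisation replaces the cyclocondensation. It sets out from 11 and 10 and returns at 8.
- Compound 11 is deprotonated with LiN(SiMe3)2 and acetylated with acetyl chloride at the γ-carbon to give 6-(2-oxopropyl)-2,2-dimethyl-4H-1,3-dioxin-4-one F1.
- The dianion of F1 (LiN(iPr)2, 2 equiv) is acylated with 10 to give 6-(2,4-dioxoundecyl)-2,2-dimethyl-4H-1,3-dioxin-4-one F2.
- Heating F2 with benzyl alcohol in toluene at 110 °C expels acetone by a retro-hetero-Diels–Alder reaction. The acylketene 3,5,7-trioxotetradec-1-en-1-one F3 is trapped as benzyl 3,5,7-trioxotetradecanoate F4.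
- Cs2CO3 and then HCl close and dehydrate F4 to benzyl 2-heptyl-4,6-dihydroxybenzoate F5.
- MeI (1 equiv) and K2CO3 in acetone should methylate only the C4 hydroxyl, because the C6 hydroxyl is held in a hydrogen bond to the ester. This gives 8.

**Step 10.**
- What may go wrong: phenoxide may cleave the triflate at sulfur. Reductive elimination from the rather electron-poor phenoxide may be slow. The phenoxide may also attack an acetonide carbonyl at 100 °C.
- Fallback: an oxidative copper coupling at mild temperature, setting out from 9 and returning at 16.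
- Miyaura borylation of 9 (PdCl2(dppf), bis(pinacolato)diboron, KOAc, dioxane, 80 °C) gives benzyl 2-heptyl-4-methoxy-6-(4,4,5,5-tetramethyl-1,3,2-dioxaborolan-2-yl)benzoate F6.
- F6 is joined to phenol 15 by a Chan–Lam–Evans coupling (Cu(OAc)2, pyridine, B(OH)3, 4 Å molecular sieves, MeCN, air) to give 16.

**Step 8.**
- What may go wrong: acyl transfer to the hindered, methoxy-bearing terminus of the dianion may be sluggish. Proton exchange with the α-methylene group of the amide could then take over.
- Fallback: a carbonyl addition followed by an oxidation replaces the acyl transfer. It sets out from 13 and returns at 14.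
- The dianion of 13 adds at −78 °C to commercial octanal, a far faster electrophile. This gives 6-(4-hydroxy-3-methoxy-2-oxoundecyl)-2,2-dimethyl-4H-1,3-dioxin-4-one F7 as a mixture of diastereomers whose centres are erased later.
- Dess–Martin periodinane in CH2Cl2 oxidises the secondary alcohol of F7 to give 14.

**Further compounds**
F1 | step 4 | 6-(2-oxopropyl)-2,2-dimethyl-4H-1,3-dioxin-4-one | CC(=O)CC1=CC(=O)OC(C)(C)O1
F2 | step 4 | 6-(2,4-dioxoundecyl)-2,2-dimethyl-4H-1,3-dioxin-4-one | CCCCCCCC(=O)CC(=O)CC1=CC(=O)OC(C)(C)O1
F3 | step 4 | 3,5,7-trioxotetradec-1-en-1-one (acylketene) | CCCCCCCC(=O)CC(=O)CC(=O)C=C=O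
F4 | step 4 | benzyl 3,5,7-trioxotetradecanoate | CCCCCCCC(=O)CC(=O)CC(=O)CC(=O)OCc1ccccc1
F5 | step 4 | benzyl 2-heptyl-4,6-dihydroxybenzoate | CCCCCCCc1cc(O)cc(O)c1C(=O)OCc1ccccc1
F6 | step 10 | benzyl 2-heptyl-4-methoxy-6-(4,4,5,5-tetramethyl-1,3,2-dioxaborolan-2-yl)benzoate | CCCCCCCc1cc(OC)cc(B2OC(C)(C)C(C)(C)O2)c1C(=O)OCc1ccccc1
F7 | step 8 | 6-(4-hydroxy-3-methoxy-2-oxoundecyl)-2,2-dimethyl-4H-1,3-dioxin-4-one (mixture of racemic diastereomers) | CCCCCCCC(O)C(OC)C(=O)CC1=CC(=O)OC(C)(C)O1
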